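Retrosynthesis: the three O–Si bonds and the pyran ether bond O1'–C2' are cut first. The benzene ring of the chroman is then cut at C8a'–C8', C7'–C6' and C8a'–C4a' into a 3-(benzofuran-2-yl)-2,4-diprenylcyclobutenone and (triisopropylsilyloxy)ethyne (primed locants: chroman; plain locants: benzofuran).
Enabling feature: that ring is a resorcinol (O on C7' and C8a', H on C8'). Its C5', meta to both oxygens, carries benzofuran C2 and lies between the alkylated carbons C4a' and C6'. C4a'–C5'–C6' maps onto C4–C3–C2 of the cyclobutenone, C8a' is its carbonyl carbon and C7'–C8' is the alkyne.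
The cyclobutenone is cut at C2–C5' into a 2-lithiobenzofuran and 3-ethoxy-2,4-diprenylcyclobutenone, which is the thermal dimer (minus ethene) of prenylated ethoxyethyne.
Forward ring order: furan ring (copper-catalysed C–O closure on diformylphloroglucinol), four-membered ring ([2+2]), benzene ring (benzannulation), pyran ring (selenoetherification, then tin hydride).
Stereochemistry: the single centre (R, the benzylic carbon on C7) comes from a ligand-controlled copper-catalysed SN2' methylation of an (E)-2-methylallyl chloride. It later meets no acid able to protonate the isopropenyl group, and the transient centres (cyclobutenone C4, C3'–Se) are erased.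

Key step: step 12

Assumption: 2,4,6-trihydroxybenzene-1,3-dicarbaldehyde is taken as a catalogue compound; it is also one double Vilsmeier formylation away from phloroglucinol.
Assumption: the enantiomer of the phosphoramidite that delivers the R product in step 7 is fixed by configurational assay, and the route is written for it.

Step 1
Reactants: 1 2,4,6-trihydroxybenzene-1,3-dicarbaldehyde
Product: 2 4,6-bis(tert-butyldimethylsilyloxy)-2-hydroxybenzene-1,3-dicarbaldehyde
Conditions: TBSCl (2.1 equiv), Et3N, DMAP (cat.), CH2Cl2, 0 °C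
Reagents that add atoms: tert-butyldimethylsilyl chloride, CC(C)(C)[Si](C)(C)Cl
Why: Silyl ether formation goes to the two equivalent outer phenols, because the inner hydroxyl lies between both formyl groups, is chelated and shielded, and any silyl ether formed there is the most labile one and falls off on work-up.

Step 2
Reactants: 2 4,6-bis(tert-butyldimethylsilyloxy)-2-hydroxybenzene-1,3-dicarbaldehyde
Product: 3 4,6-bis(tert-butyldimethylsilyloxy)-3-(2,2-dibromoethenyl)-2-hydroxybenzaldehyde
Conditions: CBr4, PPh3, Zn dust (1.1 equiv each, ylide preformed), CH2Cl2, 0 °C → rt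
Reagents that add atoms: tetrabromomethane, BrC(Br)(Br)Br
Why: Ramirez dibromo-olefination with one equivalent of the preformed, weakly basic ylide converts one of the two equivalent formyl groups, and over-reaction is held back because loss of the first acceptor leaves the second formyl group on a more electron-rich ring and tied up in the hydrogen bond of the free phenol; recovered 2 is recycled.

Step 3
Reactants: 3 4,6-bis(tert-butyldimethylsilyloxy)-3-(2,2-dibromoethenyl)-2-hydroxybenzaldehyde
Product: 4 2-bromo-4,6-bis(tert-butyldimethylsilyloxy)-1-benzofuran-7-carbaldehyde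
Conditions: CuI (5 mol %), K3PO4 (2 equiv), THF, 80 °C
Reagents that add atoms: none
Why: Copper-catalysed intramolecular Ullmann-type C–O coupling of a 2-(2,2-dibromoethenyl)phenol is an established entry to 2-bromobenzofurans, and since the inner hydroxyl is the only free one the furan oxygen must end up beside the carbon that bears the remaining formyl group, which fixes the C7 substitution pattern.

Step 4
Reactants: 4 2-bromo-4,6-bis(tert-butyldimethylsilyloxy)-1-benzofuran-7-carbaldehyde
Product: 5 ethyl (E)-3-[2-bromo-4,6-bis(tert-butyldimethylsilyloxy)-1-benzofuran-7-yl]-2-methylprop-2-enoate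
Conditions: Ph3P=C(CH3)CO2Et, PhMe, 90 °C
Reagents that add atoms: ethyl 2-(triphenylphosphoranylidene)propanoate, CCOC(=O)C(C)=P(c1ccccc1)(c1ccccc1)c1ccccc1
Why: Wittig olefination with a stabilised α-methyl ylide gives the E-trisubstituted enoate and tolerates the aryl silyl ethers and the bromide.

Step 5
Reactants: 5 ethyl (E)-3-[2-bromo-4,6-bis(tert-butyldimethylsilyloxy)-1-benzofuran-7-yl]-2-methylprop-2-enoate
Product: 6 (E)-3-[2-bromo-4,6-bis(tert-butyldimethylsilyloxy)-1-benzofuran-7-yl]-2-methylprop-2-en-1-ol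
Conditions: i-Bu2AlH (2.3 equiv), CH2Cl2, −78 °C; aq. potassium sodium tartrate
Reagents that add atoms: none
Why: 1,2-Reduction of the enoate with two hydride equivalents at low temperature gives the allylic alcohol with the E geometry kept and leaves the C–Br and O–Si bonds alone.

Step 6
Reactants: 6 (E)-3-[2-bromo-4,6-bis(tert-butyldimethylsilyloxy)-1-benzofuran-7-yl]-2-methylprop-2-en-1-ol
Product: 7 2-bromo-4,6-bis(tert-butyldimethylsilyloxy)-7-[(E)-3-chloro-2-methylprop-1-enyl]-1-benzofuran
Conditions: PPh3, (Cl3C)2CO, CH2Cl2, −20 → 0 °C; used at once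
Reagents that add atoms: hexachloroacetone, ClC(Cl)(Cl)C(=O)C(Cl)(Cl)Cl
Why: Appel-type chlorination with PPh3 and hexachloroacetone runs under neutral conditions by SN2 displacement of the alkoxyphosphonium ion, so that the primary allylic chloride forms without allylic shift or loss of geometry despite the electron-rich arene.

Step 7
Reactants: 7 2-bromo-4,6-bis(tert-butyldimethylsilyloxy)-7-[(E)-3-chloro-2-methylprop-1-enyl]-1-benzofuran
Product: 8 2-bromo-4,6-bis(tert-butyldimethylsilyloxy)-7-[(2R)-3-methylbut-3-en-2-yl]-1-benzofuran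
Conditions: MeMgBr (slow addition), Cu(O2CC4H3S) (copper thiophene-2-carboxylate, 3 mol %), O,O'-(biphenyl-2,2'-diyl) N,N-bis[1-(2-methoxyphenyl)ethyl]phosphoramidite (3.3 mol %; non-meso ligand, enantiomer chosen for (R)-8), CH2Cl2, −78 °C
Reagents that add atoms: methylmagnesium bromide, C[Mg]Br
Why: Copper-catalysed asymmetric allylic alkylation of 2-substituted cinnamyl-type chlorides with Grignard reagents is known to give the SN2' product with a 1,1-disubstituted alkene: the chiral phosphoramidite–copper complex binds one face of the E alkene, oxidative addition anti to chloride places trivalent copper on the benzylic carbon and fast reductive elimination delivers methyl there, which sets the R centre under ligand control.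

Step 8
Reactants: 9 ethoxyethyne; 10 1-bromo-3-methylbut-2-ene (prenyl bromide)
Product: 12 1-ethoxy-5-methylhex-4-en-1-yne, via lithium ethoxyacetylide 11 (not isolated)
Conditions: n-BuLi, THF, −78 °C; then 10, DMPU, −78 °C → rt
Reagents that add atoms: none
Why: Alkylation of a lithium alkoxyacetylide with a primary allylic bromide in THF with a dipolar cosolvent is a standard SN2 route to 1-alkoxyalk-1-ynes.

Step 9
Reactants: 12 1-ethoxy-5-methylhex-4-en-1-yne (two molecules)
Product: 14 3-ethoxy-2,4-bis(3-methylbut-2-enyl)cyclobut-2-en-1-one, via prenylketene 13 (not isolated)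
Conditions: neat under argon, 120 °C
Reagents that add atoms: none
Why: Thermolysis of 1-ethoxyalk-1-ynes is the classical route to 2,4-dialkyl-3-ethoxycyclobutenones: a retro-ene loss of ethene from part of 12 gives ketene 13, whose carbonyl carbon is attacked by the alkyl-bearing carbon of unchanged 12 in a regioselective [2+2] cycloaddition, which sidesteps the β-lactone dimers that monoalkylketenes form on their own.

Step 10
Reactants: 8 2-bromo-4,6-bis(tert-butyldimethylsilyloxy)-7-[(2R)-3-methylbut-3-en-2-yl]-1-benzofuran; 14 3-ethoxy-2,4-bis(3-methylbut-2-enyl)cyclobut-2-en-1-one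
Product: 17 3-{4,6-bis(tert-butyldimethylsilyloxy)-7-[(2R)-3-methylbut-3-en-2-yl]-1-benzofuran-2-yl}-2,4-bis(3-methylbut-2-enyl)cyclobut-2-en-1-one (C4 epimers), via 2-lithiobenzofuran 15 (not isolated), via tertiary cyclobutenol 16 (not isolated)
Conditions: 8, n-BuLi, THF, −78 °C; 14, −78 °C; then 1 M aq. HCl, THF, 0 °C
Reagents that add atoms: water, O
Why: Bromine–lithium exchange, 1,2-addition of the aryllithium to the vinylogous ester and acid-induced ionisation–hydrolysis with carbonyl transposition is the standard way from 3-alkoxycyclobutenones to 3-substituted cyclobutenones; the doubly stabilised cation forms in cold dilute acid that spares silyl ethers and alkenes, and the C4 epimers need not be separated.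

Step 11
Reactants: 18 ethyne
Product: 21 (triisopropylsilyloxy)ethyne, via lithium acetylide 19 (not isolated), via lithium ethynolate 20 (not isolated)
Conditions: ethyne (excess, satd. in THF), n-BuLi, −78 °C; t-BuOOLi [t-BuOOH, LiN(SiMe3)2, THF, −78 °C], −78 → −10 °C under ethyne; i-Pr3SiOTf, −78 → 0 °C
Reagents that add atoms: tert-butyl hydroperoxide, CC(C)(C)OO; triisopropylsilyl trifluoromethanesulfonate, CC(C)[Si](C(C)C)(C(C)C)OS(=O)(=O)C(F)(F)F
Why: Oxidation of a lithium acetylide with lithium tert-butyl peroxide gives the lithium ynolate, and the hard, bulky silyl triflate then reacts at oxygen, the established two-stage route to triisopropylsilyl ynol ethers; excess ethyne keeps the monolithium acetylide from disproportionating.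

Step 12
Reactants: 17 3-{4,6-bis(tert-butyldimethylsilyloxy)-7-[(2R)-3-methylbut-3-en-2-yl]-1-benzofuran-2-yl}-2,4-bis(3-methylbut-2-enyl)cyclobut-2-en-1-one; 21 (triisopropylsilyloxy)ethyne
Product: 26 3-{4,6-bis(tert-butyldimethylsilyloxy)-7-[(2R)-3-methylbut-3-en-2-yl]-1-benzofuran-2-yl}-2,4-bis(3-methylbut-2-enyl)-5-(triisopropylsilyloxy)phenol, via vinylketene 22 (not isolated), via alkenylcyclobutenone 23 (not isolated), via dienylketene 24 (not isolated), via cyclohexadienone 25 (not isolated)
Conditions: 21 (2 equiv), PhMe (0.4 M), sealed tube, 80 °C then 110 °C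
Reagents that add atoms: none
Why: Heating opens 17 by conrotatory 4π electrocyclic cleavage of C1–C4, the C4 prenyl group turning outward, to vinylketene 22; the nucleophilic CH carbon of 21 attacks the ketene carbonyl carbon and the silyloxy-bearing carbon bonds to the prenyl-bearing ketene carbon, a regioselective [2+2] cycloaddition that gives 23 and forms C8a'–C8' and C7'–C6'. A second 4π opening of 23 gives dienylketene 24, whose disrotatory 6π electrocyclisation re-forms C8a'–C4a' and closes the only new ring, the benzene ring, and tautomerisation of dienone 25 gives phenol 26. This is the Danheiser benzannulation in its cyclobutenone/siloxyalkyne form, the known route to resorcinol monosilyl ethers. No stereocentre is created: the sp3 carbon C4 of 17 and the quaternary carbon of 23 both become arene carbons, so the epimer mixture converges, and the remote R centre takes no part. The selectivity needed is regiochemical and is secured by the polarity match of ketene and ynol ether, which leaves the free OH on C8a' beside one prenyl group and the silyl ether on C7' beside the other. The excess of 21 keeps ketene capture faster than acylation of 26 by 22 or a 1,5-hydrogen shift.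

Step 13
Reactants: 26 3-{4,6-bis(tert-butyldimethylsilyloxy)-7-[(2R)-3-methylbut-3-en-2-yl]-1-benzofuran-2-yl}-2,4-bis(3-methylbut-2-enyl)-5-(triisopropylsilyloxy)phenol
Product: 27 5-{4,6-bis(tert-butyldimethylsilyloxy)-7-[(2R)-3-methylbut-3-en-2-yl]-1-benzofuran-2-yl}-2,2-dimethyl-6-(3-methylbut-2-enyl)-3-(phenylselanyl)-7-(triisopropylsilyloxy)chromane (C3' epimers)
Conditions: N-(phenylselanyl)phthalimide (1.05 equiv), camphorsulfonic acid (5 mol %), CH2Cl2, −78 → −20 °C
Reagents that add atoms: N-(phenylselanyl)phthalimide, O=C1c2ccccc2C(=O)N1[Se]c1ccccc1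
Why: Phenylselenoetherification of an ortho-prenylphenol closes the 2,2-dimethylchroman by 6-endo Markovnikov opening of the seleniranium ion; seleniranium formation is reversible and only the prenyl group beside the one free phenol has a nucleophile in reach, no Brønsted acid strong enough to protonate the isopropenyl group (which would invite a benzylic hydride shift and loss of the R centre) is present, and the new C3' centre is unimportant because step 14 removes it.

Step 14
Reactants: 27 5-{4,6-bis(tert-butyldimethylsilyloxy)-7-[(2R)-3-methylbut-3-en-2-yl]-1-benzofuran-2-yl}-2,2-dimethyl-6-(3-methylbut-2-enyl)-3-(phenylselanyl)-7-(triisopropylsilyloxy)chromane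
Product: 28 5-{4,6-bis(tert-butyldimethylsilyloxy)-7-[(2R)-3-methylbut-3-en-2-yl]-1-benzofuran-2-yl}-2,2-dimethyl-6-(3-methylbut-2-enyl)-7-(triisopropylsilyloxy)chromane
Conditions: n-Bu3SnH (0.2 M), AIBN (cat.), PhH, 80 °C
Reagents that add atoms: none
Why: Radical deselenation with tin hydride replaces the C3'–Se bond by C–H, the secondary radical being quenched by the concentrated stannane faster than it can add to the neighbouring π systems, and isolated alkenes and aryl silyl ethers are inert.

Step 15
Reactants: 28 5-{4,6-bis(tert-butyldimethylsilyloxy)-7-[(2R)-3-methylbut-3-en-2-yl]-1-benzofuran-2-yl}-2,2-dimethyl-6-(3-methylbut-2-enyl)-7-(triisopropylsilyloxy)chromane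
Product: 29 2-[7-hydroxy-2,2-dimethyl-6-(3-methylbut-2-enyl)chroman-5-yl]-7-[(2R)-3-methylbut-3-en-2-yl]-1-benzofuran-4,6-diol (CNP0325834.1)
Conditions: n-Bu4NF, AcOH (3.5 equiv each), THF, 0 °C → rt
Reagents that add atoms: none
Why: Fluoride cleaves the three aryl silyl ethers, and the acetic acid buffer keeps the electron-rich phenolates protonated without being acidic enough to cyclise a phenol onto the prenyl or isopropenyl group, so that the R centre is untouched.

Compound list
1 | 2,4,6-trihydroxybenzene-1,3-dicarbaldehyde | O=Cc1c(O)cc(O)c(C=O)c1O | starting material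
2 | 4,6-bis(tert-butyldimethylsilyloxy)-2-hydroxybenzene-1,3-dicarbaldehyde | O=Cc1c(O[Si](C)(C)C(C)(C)C)cc(O[Si](C)(C)C(C)(C)C)c(C=O)c1O | intermediate
3 | 4,6-bis(tert-butyldimethylsilyloxy)-3-(2,2-dibromoethenyl)-2-hydroxybenzaldehyde | O=Cc1c(O[Si](C)(C)C(C)(C)C)cc(O[Si](C)(C)C(C)(C)C)c(C=C(Br)Br)c1O | intermediate
4 | 2-bromo-4,6-bis(tert-butyldimethylsilyloxy)-1-benzofuran-7-carbaldehyde | O=Cc1c(O[Si](C)(C)C(C)(C)C)cc(O[Si](C)(C)C(C)(C)C)c2cc(Br)oc12 | intermediate
5 | ethyl (E)-3-[2-bromo-4,6-bis(tert-butyldimethylsilyloxy)-1-benzofuran-7-yl]-2-methylprop-2-enoate | CCOC(=O)/C(C)=C/c1c(O[Si](C)(C)C(C)(C)C)cc(O[Si](C)(C)C(C)(C)C)c2cc(Br)oc12 | intermediate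
6 | (E)-3-[2-bromo-4,6-bis(tert-butyldimethylsilyloxy)-1-benzofuran-7-yl]-2-methylprop-2-en-1-ol | OC/C(C)=C/c1c(O[Si](C)(C)C(C)(C)C)cc(O[Si](C)(C)C(C)(C)C)c2cc(Br)oc12 | intermediate
7 | 2-bromo-4,6-bis(tert-butyldimethylsilyloxy)-7-[(E)-3-chloro-2-methylprop-1-enyl]-1-benzofuran | ClC/C(C)=C/c1c(O[Si](C)(C)C(C)(C)C)cc(O[Si](C)(C)C(C)(C)C)c2cc(Br)oc12 | intermediate
8 | 2-bromo-4,6-bis(tert-butyldimethylsilyloxy)-7-[(2R)-3-methylbut-3-en-2-yl]-1-benzofuran | C=C(C)[C@@H](C)c1c(O[Si](C)(C)C(C)(C)C)cc(O[Si](C)(C)C(C)(C)C)c2cc(Br)oc12 | intermediate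
9 | ethoxyethyne | C#COCC | starting material
10 | 1-bromo-3-methylbut-2-ene | CC(C)=CCBr | starting material
11 | lithium ethoxyacetylide | [Li]C#COCC | intermediate (not isolated)
12 | 1-ethoxy-5-methylhex-4-en-1-yne | CCOC#CCC=C(C)C | intermediate
13 | 5-methylhexa-1,4-dien-1-one (prenylketene) | O=C=CCC=C(C)C | intermediate (not isolated)
14 | 3-ethoxy-2,4-bis(3-methylbut-2-enyl)cyclobut-2-en-1-one (racemic) | CCOC1=C(CC=C(C)C)C(=O)C1CC=C(C)C | intermediate
15 | 4,6-bis(tert-butyldimethylsilyloxy)-2-lithio-7-[(2R)-3-methylbut-3-en-2-yl]-1-benzofuran | C=C(C)[C@@H](C)c1c(O[Si](C)(C)C(C)(C)C)cc(O[Si](C)(C)C(C)(C)C)c2cc([Li])oc12 | intermediate (not isolated)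
16 | 1-{4,6-bis(tert-butyldimethylsilyloxy)-7-[(2R)-3-methylbut-3-en-2-yl]-1-benzofuran-2-yl}-3-ethoxy-2,4-bis(3-methylbut-2-enyl)cyclobut-2-en-1-ol (formed as lithium alkoxide, drawn protonated, ring centres mixed) | C=C(C)[C@@H](C)c1c(O[Si](C)(C)C(C)(C)C)cc(O[Si](C)(C)C(C)(C)C)c2cc(C3(O)C(CC=C(C)C)=C(OCC)C3CC=C(C)C)oc12 | intermediate (not isolated)
17 | 3-{4,6-bis(tert-butyldimethylsilyloxy)-7-[(2R)-3-methylbut-3-en-2-yl]-1-benzofuran-2-yl}-2,4-bis(3-methylbut-2-enyl)cyclobut-2-en-1-one (C4 epimers) | C=C(C)[C@@H](C)c1c(O[Si](C)(C)C(C)(C)C)cc(O[Si](C)(C)C(C)(C)C)c2cc(C3=C(CC=C(C)C)C(=O)C3CC=C(C)C)oc12 | intermediate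
18 | ethyne | C#C | starting material
19 | lithium acetylide | [Li]C#C | intermediate (not isolated)
20 | lithium ethynolate | [Li]OC#C | intermediate (not isolated)
21 | (triisopropylsilyloxy)ethyne | C#CO[Si](C(C)C)(C(C)C)C(C)C | intermediate
22 | vinylketene from 4π opening of 17 (terminal prenyl group turned away from the ketene) | C=C(C)[C@@H](C)c1c(O[Si](C)(C)C(C)(C)C)cc(O[Si](C)(C)C(C)(C)C)c2cc(C(\C(CC=C(C)C)=C=O)=C/CC=C(C)C)oc12 | intermediate (not isolated)
23 | 4-alkenyl-4-(3-methylbut-2-enyl)-3-(triisopropylsilyloxy)cyclobut-2-en-1-one, the [2+2] adduct | C=C(C)[C@@H](C)c1c(O[Si](C)(C)C(C)(C)C)cc(O[Si](C)(C)C(C)(C)C)c2cc(C(=C/CC=C(C)C)\C3(CC=C(C)C)C(=O)C=C3O[Si](C(C)C)(C(C)C)C(C)C)oc12 | intermediate (not isolated)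
24 | dienylketene from 4π opening of 23 (alkenyl group turned toward the ketene) | C=C(C)[C@@H](C)c1c(O[Si](C)(C)C(C)(C)C)cc(O[Si](C)(C)C(C)(C)C)c2cc(C(=C/CC=C(C)C)\C(CC=C(C)C)=C(/C=C=O)O[Si](C(C)C)(C(C)C)C(C)C)oc12 | intermediate (not isolated)
25 | cyclohexa-2,4-dien-1-one from 6π closure of 24 | C=C(C)[C@@H](C)c1c(O[Si](C)(C)C(C)(C)C)cc(O[Si](C)(C)C(C)(C)C)c2cc(C3=C(CC=C(C)C)C(O[Si](C(C)C)(C(C)C)C(C)C)=CC(=O)C3CC=C(C)C)oc12 | intermediate (not isolated)
26 | 3-{4,6-bis(tert-butyldimethylsilyloxy)-7-[(2R)-3-methylbut-3-en-2-yl]-1-benzofuran-2-yl}-2,4-bis(3-methylbut-2-enyl)-5-(triisopropylsilyloxy)phenol | C=C(C)[C@@H](C)c1c(O[Si](C)(C)C(C)(C)C)cc(O[Si](C)(C)C(C)(C)C)c2cc(-c3c(CC=C(C)C)c(O[Si](C(C)C)(C(C)C)C(C)C)cc(O)c3CC=C(C)C)oc12 | intermediate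
27 | 5-{4,6-bis(tert-butyldimethylsilyloxy)-7-[(2R)-3-methylbut-3-en-2-yl]-1-benzofuran-2-yl}-2,2-dimethyl-6-(3-methylbut-2-enyl)-3-(phenylselanyl)-7-(triisopropylsilyloxy)chromane (C3' epimers) | C=C(C)[C@@H](C)c1c(O[Si](C)(C)C(C)(C)C)cc(O[Si](C)(C)C(C)(C)C)c2cc(-c3c(CC=C(C)C)c(O[Si](C(C)C)(C(C)C)C(C)C)cc4OC(C)(C)C([Se]c5ccccc5)Cc34)oc12 | intermediate
28 | 5-{4,6-bis(tert-butyldimethylsilyloxy)-7-[(2R)-3-methylbut-3-en-2-yl]-1-benzofuran-2-yl}-2,2-dimethyl-6-(3-methylbut-2-enyl)-7-(triisopropylsilyloxy)chromane | C=C(C)[C@@H](C)c1c(O[Si](C)(C)C(C)(C)C)cc(O[Si](C)(C)C(C)(C)C)c2cc(-c3c(CC=C(C)C)c(O[Si](C(C)C)(C(C)C)C(C)C)cc4OC(C)(C)CCc34)oc12 | intermediate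
29 | 2-[7-hydroxy-2,2-dimethyl-6-(3-methylbut-2-enyl)chroman-5-yl]-7-[(2R)-3-methylbut-3-en-2-yl]-1-benzofuran-4,6-diol (CNP0325834.1) | C=C(C)[C@@H](C)c1c(O)cc(O)c2cc(-c3c(CC=C(C)C)c(O)cc4c3CCC(C)(C)O4)oc12 | target

Total steps: 15. Longest linear sequence: 12 (steps 1–7, 10, 12–15).

Steps most likely to fail

Step 12. Capture of the fully substituted ketene carbon by the alkyne may be slower than decay of the ketene (1,5-hydrogen shift, acylation of the product phenol), because the benzofuran and the triisopropylsilyl group crowd the quaternary carbon that forms. The fallback makes the biaryl bond after the ring. It sets out from 14 and 8. n-Bu3SnLi (from n-Bu3SnH and LiN(i-Pr)2, THF, −78 °C) adds to 14, and dilute acid gives 2,4-bis(3-methylbut-2-enyl)-3-(tributylstannyl)cyclobut-2-en-1-one F1, in which the long C–Sn bond holds the bulk away from the ketene terminus. The same thermal annulation of F1 with 21 gives 2,4-bis(3-methylbut-2-enyl)-3-(tributylstannyl)-5-(triisopropylsilyloxy)phenol F2. Stille coupling of F2 with 8 (Pd2(dba)3, AsPh3, CuI, DMF, 60 °C) forms C2–C5' and comes back to the route at 26.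

Step 11. Three processes may deplete 21: the monolithium acetylide may disproportionate on warming, the unhindered ynolate may be silylated at carbon, and the terminal siloxyalkyne may drift to the silylketene by a 1,3-silyl shift during isolation. The fallback sets out from 17 and uses an internal siloxyalkyne with a traceless cap. The same oxidation and silylation applied to commercial (trimethylsilyl)ethyne gives trimethyl[(triisopropylsilyloxy)ethynyl]silane F3. Heating F3 with 17 as in step 12 gives the 6-trimethylsilyl derivative of phenol 26 (silicon on C8') F4. Brief treatment of F4 with CF3CO2H (1 equiv, CH2Cl2, −40 °C) removes the silyl group by ipso-protonation of a carbon that is ortho to both oxygens, a process far faster than protonation of an isolated alkene. The route is rejoined at 26.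

Step 7. The electron-rich allylic chloride may ionise, methyl may be delivered to the primary carbon (SN2 leakage), and facial selectivity beside the ortho silyloxy group may be insufficient.

Further compounds
F1 | step 12 | 2,4-bis(3-methylbut-2-enyl)-3-(tributylstannyl)cyclobut-2-en-1-one | CCCC[Sn](CCCC)(CCCC)C1=C(CC=C(C)C)C(=O)C1CC=C(C)C
F2 | step 12 | 2,4-bis(3-methylbut-2-enyl)-3-(tributylstannyl)-5-(triisopropylsilyloxy)phenol | Oc1cc(O[Si](C(C)C)(C(C)C)C(C)C)c(CC=C(C)C)c([Sn](CCCC)(CCCC)CCCC)c1CC=C(C)C
F3 | step 11 | trimethyl[(triisopropylsilyloxy)ethynyl]silane | C[Si](C)(C)C#CO[Si](C(C)C)(C(C)C)C(C)C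
F4 | step 11 | 3-{4,6-bis(tert-butyldimethylsilyloxy)-7-[(2R)-3-methylbut-3-en-2-yl]-1-benzofuran-2-yl}-2,4-bis(3-methylbut-2-enyl)-5-(triisopropylsilyloxy)-6-(trimethylsilyl)phenol | C=C(C)[C@@H](C)c1c(O[Si](C)(C)C(C)(C)C)cc(O[Si](C)(C)C(C)(C)C)c2cc(-c3c(CC=C(C)C)c(O[Si](C(C)C)(C(C)C)C(C)C)c([Si](C)(C)C)c(O)c3CC=C(C)C)oc12
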